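**Plan**

- Retrosynthesis: one hydride step takes C9–OH and the ring B side-chain CH2OH back to an N-acyl oxazolidinone and a methyl ester; then the C7–OH bond (water) and the C8–O4' ether bond (phenoxyl radical pairing) are cut, leaving an N-feruloyl oxazolidinone and a 4-alkyl-2,6-dimethoxyphenol.
- Enabling feature: the C8–O4' ether joins the C7–C9 chain of ring A to a ring B oxygen flanked by methoxy groups at C3' and C5', with alkyl at C1'. Such a phenoxyl radical can bond lastingly only through O4', and the C7 hydroxyl marks where water meets the ring A quinone methide that the coupling leaves.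
- Forward: ferulic acid is O-acetylated, joined to (S)-4-benzyloxazolidin-2-one and deacetylated; sinapic acid is esterified and hydrogenated; anodic co-oxidation joins the two at C8–O4', acidic water adds at C7, and LiBH4 reduces imide and ester. No ring is formed.
- Stereochemistry: C8 from the magnesium-chelated (S)-auxiliary (aryloxyl radical enters anti to benzyl); C7 from substrate-controlled erythro addition of water to the quinone methide.

Key step: step 6

Remark: lignan numbering is used (ring A carries C7–C9, ring B atoms are primed). The target is read from its SMILES as erythro (7S,8R). At C8 the descriptor is S in the acyl oxazolidinones and R in the target with the same arrangement in space, because C9 falls below C7 in priority on reduction.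

**Route**

Step 1
Reactants: 1 ferulic acid
Product: 2 (E)-3-(4-acetoxy-3-methoxyphenyl)prop-2-enoic acid (4-O-acetylferulic acid)
Conditions: Ac2O, aq. NaOH, 0 °C → rt; then aq. HCl
Reagents that add atoms: acetic anhydride, CC(=O)OC(C)=O
Why: Schotten–Baumann O-acylation of the phenoxide, in which the carboxylate is not durably acylated in water and the acid precipitates on acidification.

Step 2
Reactants: 2 4-O-acetylferulic acid; 3 (S)-4-benzyloxazolidin-2-one
Product: 5 (S)-3-[(E)-3-(4-acetoxy-3-methoxyphenyl)prop-2-enoyl]-4-benzyloxazolidin-2-one, via mixed pivalic anhydride 4 (not isolated)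
Conditions: PivCl, Et3N, THF, −20 °C; then 3, LiCl, −20 °C → rt
Reagents that add atoms: none
Why: N-acylation of the oxazolidinone through a mixed anhydride, in which the hindered pivaloyl carbonyl directs attack to the cinnamoyl carbonyl and the mild LiCl/Et3N activation spares the aryl acetate and the E double bond.

Step 3
Reactants: 5 O-acetylated N-feruloyl oxazolidinone
Product: 6 (S)-4-benzyl-3-[(E)-3-(4-hydroxy-3-methoxyphenyl)prop-2-enoyl]oxazolidin-2-one
Conditions: NH4OAc, MeOH/THF/H2O, rt
Reagents that add atoms: none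
Why: chemoselective transesterification of the aryl acetate, the most electrophilic acyl group present because of its phenoxide leaving group, under near-neutral conditions that should leave the N-acyl oxazolidinone intact.

Step 4
Reactants: 7 sinapic acid
Product: 8 methyl (E)-3-(4-hydroxy-3,5-dimethoxyphenyl)prop-2-enoate (methyl sinapate)
Conditions: MeOH, H2SO4 (cat.), reflux
Reagents that add atoms: methanol, CO
Why: Fischer esterification, to which the phenol and the electron-rich cinnamate double bond are inert.

Step 5
Reactants: 8 methyl sinapate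
Product: 9 methyl 3-(4-hydroxy-3,5-dimethoxyphenyl)propanoate
Conditions: H2 (1 atm), Pd/C (palladium on carbon), MeOH, rt
Reagents that add atoms: none
Why: heterogeneous catalytic hydrogenation of the conjugated C=C, which leaves the arene, the phenol and the ester untouched at ambient pressure.

Step 6
Reactants: 6 (S)-4-benzyl-3-feruloyloxazolidin-2-one; 9 methyl 3-(4-hydroxy-3,5-dimethoxyphenyl)propanoate
Product: 11 (S)-4-benzyl-3-[(2S,3S)-3-hydroxy-3-(4-hydroxy-3-methoxyphenyl)-2-[4-(3-methoxy-3-oxopropyl)-2,6-dimethoxyphenoxy]propanoyl]oxazolidin-2-one, via ring A quinone methide 10 (not isolated)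
Conditions: graphite felt anode, Pt cathode, undivided cell, constant current (about 1.5 F per mol of 6, stopped at partial conversion); 9 (3 equiv), Mg(ClO4)2 (0.1 M), 2,6-lutidine/2,6-lutidinium perchlorate, dry MeCN, −30 °C; then poured into THF/aq. citric acid (pH about 2.5), 0 °C
Reagents that add atoms: water, O
Why: Proposed new method: both phenols are turned into phenoxyl radicals by loss of one electron and one proton (at the anode or by hydrogen-atom exchange between them, lutidine carrying the protons to the cathode); the ring B radical, blocked at C3', C5' and C1', can bond lastingly only through O4' and pairs with C8, the spin-bearing side-chain carbon of the feruloyl radical, to give quinone methide 10, to which water then adds at C7 under specific-acid catalysis with rearomatisation of ring A. The closest known reaction types are the Ag2O-mediated 8-O-4' cross-coupling of ferulates with 2,6-dimethoxyphenols and the auxiliary-controlled oxidative dimerisation of feruloyl imides; what is new is auxiliary control of an 8-O-4' cross-coupling with anodic generation of the radicals, and no ring closes. C8 is set by the auxiliary: Mg(ClO4)2 binds the two imide carbonyls syn, which fixes the s-cis enoyl conformer and puts the benzyl group over one face of C8, so the aryloxyl radical should enter on the other face, in the sense of alkylation of the chelated enolates (8S in 10 and 11, the arrangement that becomes 8R in the target). C7 is set by the substrate: in the conformer of 10 that minimises A(1,3) strain, C8–H lies in the plane of the exocyclic double bond and water should enter anti to the 2,6-dimethoxyaryloxy group, the erythro preference known for such ethers at low pH, here untested with an imide at C9 (7S). The step needs cross- over homo-coupling, no oxidation of the product and hydration faster than loss of the acidic C8 proton from 10: the first rests on the blocked, more easily oxidised ring B phenol in excess, the second on the product remaining a non-phenolic quinone methide until the current is off and on partial conversion, the third on the weak hindered base, the low temperature and the immediate acidic quench.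

Step 7
Reactants: 11 erythro 7-hydroxy-8-aryloxy acyl oxazolidinone
Product: 12 (1S,2R)-1-(4-hydroxy-3-methoxyphenyl)-2-[4-(3-hydroxypropyl)-2,6-dimethoxyphenoxy]propane-1,3-diol (IN0404)
Conditions: LiBH4 (excess), THF/MeOH, 0 °C → rt; aq. NH4Cl
Reagents that add atoms: none
Why: reductive cleavage of the N-acyl oxazolidinone by hydride attack at the exocyclic carbonyl, with reduction of the methyl ester by methanol-activated LiBH4 in the same operation, neither of which enolises C8 or touches C7.

**Compound list**

1 | ferulic acid, (E)-3-(4-hydroxy-3-methoxyphenyl)prop-2-enoic acid | COc1cc(/C=C/C(=O)O)ccc1O | starting material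
2 | (E)-3-(4-acetoxy-3-methoxyphenyl)prop-2-enoic acid | COc1cc(/C=C/C(=O)O)ccc1OC(C)=O | intermediate
3 | (S)-4-benzyloxazolidin-2-one | O=C1N[C@@H](Cc2ccccc2)CO1 | starting material
4 | (E)-3-(4-acetoxy-3-methoxyphenyl)prop-2-enoic pivalic anhydride (not isolated) | COc1cc(/C=C/C(=O)OC(=O)C(C)(C)C)ccc1OC(C)=O | intermediate
5 | (S)-3-[(E)-3-(4-acetoxy-3-methoxyphenyl)prop-2-enoyl]-4-benzyloxazolidin-2-one | COc1cc(/C=C/C(=O)N2[C@@H](Cc3ccccc3)COC2=O)ccc1OC(C)=O | intermediate
6 | (S)-4-benzyl-3-[(E)-3-(4-hydroxy-3-methoxyphenyl)prop-2-enoyl]oxazolidin-2-one | COc1cc(/C=C/C(=O)N2[C@@H](Cc3ccccc3)COC2=O)ccc1O | intermediate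
7 | sinapic acid, (E)-3-(4-hydroxy-3,5-dimethoxyphenyl)prop-2-enoic acid | COc1cc(/C=C/C(=O)O)cc(OC)c1O | starting material
8 | methyl (E)-3-(4-hydroxy-3,5-dimethoxyphenyl)prop-2-enoate | COc1cc(/C=C/C(=O)OC)cc(OC)c1O | intermediate
9 | methyl 3-(4-hydroxy-3,5-dimethoxyphenyl)propanoate | COC(=O)CCc1cc(OC)c(O)c(OC)c1 | intermediate
10 | (S)-4-benzyl-3-[(2S)-2-[4-(3-methoxy-3-oxopropyl)-2,6-dimethoxyphenoxy]-3-(3-methoxy-4-oxocyclohexa-2,5-dien-1-ylidene)propanoyl]oxazolidin-2-one (quinone methide, exocyclic double-bond geometry not defined, not isolated) | COC1=CC(=C[C@@H](C(=O)N2[C@@H](Cc3ccccc3)COC2=O)Oc2c(OC)cc(CCC(=O)OC)cc2OC)C=CC1=O | intermediate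
11 | (S)-4-benzyl-3-[(2S,3S)-3-hydroxy-3-(4-hydroxy-3-methoxyphenyl)-2-[4-(3-methoxy-3-oxopropyl)-2,6-dimethoxyphenoxy]propanoyl]oxazolidin-2-one | COc1cc([C@H](O)[C@@H](C(=O)N2[C@@H](Cc3ccccc3)COC2=O)Oc2c(OC)cc(CCC(=O)OC)cc2OC)ccc1O | intermediate
12 | (1S,2R)-1-(4-hydroxy-3-methoxyphenyl)-2-[4-(3-hydroxypropyl)-2,6-dimethoxyphenoxy]propane-1,3-diol (IN0404) | COc1cc([C@H](O)[C@@H](CO)Oc2c(OC)cc(CCCO)cc2OC)ccc1O | target

**Totals**

Total step count: 7. Longest linear sequence: 5 steps (steps 1, 2, 3, 6, 7); the ring B branch (steps 4, 5) joins at step 6.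

**Steps most likely to fail**

1. Step 6. Several processes may defeat it:
- tautomerisation of the quinone methide by loss of the C8 proton before water arrives, which erases C8 and leaves an aryl enol ether;
- homo-coupling of the feruloyl radical;
- weak face selection at C8 if chelation by magnesium is incomplete in acetonitrile;
- hydration from the wrong face of C7.

Fallback with known chemistry, setting out from 9 and returning at 12:
- 9 is O-alkylated with tert-butyl bromoacetate (K2CO3, acetone) to tert-butyl 2-[4-(3-methoxy-3-oxopropyl)-2,6-dimethoxyphenoxy]acetate F1.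
- CF3CO2H in CH2Cl2 frees 2-[4-(3-methoxy-3-oxopropyl)-2,6-dimethoxyphenoxy]acetic acid F2.
- Its mixed pivalic anhydride acylates 3 (Et3N, LiCl, THF) to the aryloxyacetyl oxazolidinone F3.
- An Evans syn aldol (Bu2BOTf, i-Pr2NEt, CH2Cl2, −78 → 0 °C) with 4-benzyloxy-3-methoxybenzaldehyde should give the (2S,3R) syn aldol adduct F4. It has the required arrangement at C8 but is epimeric at C7 (threo).
- LiBH4 in THF/MeOH removes the auxiliary and reduces the methyl ester, giving the threo triol F5.
- Pivaloyl chloride in pyridine at 0 °C esterifies the two primary hydroxyl groups to the bis-pivalate F6.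
- A Mitsunobu reaction (4-nitrobenzoic acid, PPh3, DIAD, THF) inverts C7 and gives the 4-nitrobenzoate F7.
- NaOMe in MeOH removes the three esters to leave the O-benzyl ether of the target F8, and hydrogenolysis (H2, Pd/C, EtOAc) gives 12.

2. Step 7. The methyl ester may be reduced incompletely under conditions mild enough for the phenolic benzylic alcohol. Hydride may also attack the ring carbonyl of the hindered imide and open the oxazolidinone, or the C7 alkoxide may undergo retro-aldol cleavage during the long exposure.

Fallback, setting out from 11 and returning at 12: the two reductions are taken apart. NaBH4 in THF/H2O at 0 °C, which reduces the exocyclic imide carbonyl but not esters, detaches the auxiliary and gives methyl 3-(4-{[(1S,2R)-1,3-dihydroxy-1-(4-hydroxy-3-methoxyphenyl)propan-2-yl]oxy}-3,5-dimethoxyphenyl)propanoate F9. The auxiliary-free ester is then reduced on its own with i-Bu2AlH in THF/CH2Cl2 at −78 → 0 °C to 12.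

3. Step 3. Solvolysis of the N-acyl oxazolidinone (loss of the auxiliary) or conjugate addition of ammonia may accompany cleavage of the aryl acetate.

Fallback, setting out from 3 and returning at 6, with no phenol protecting group at all:
- Lithiated 3 (n-BuLi, THF, −78 °C) is acylated with bromoacetyl bromide to (S)-4-benzyl-3-(2-bromoacetyl)oxazolidin-2-one F10.
- PPh3 in toluene gives {2-[(S)-4-benzyl-2-oxooxazolidin-3-yl]-2-oxoethyl}triphenylphosphonium bromide F11.
- Aqueous NaOH converts it into the stabilised ylide (S)-4-benzyl-3-[2-(triphenylphosphoranylidene)acetyl]oxazolidin-2-one F12.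
- A Wittig reaction of F12 with unprotected vanillin in toluene at 80 °C should give 6 directly as the E isomer.

**Further compounds**

F1 | step 6 | tert-butyl 2-[4-(3-methoxy-3-oxopropyl)-2,6-dimethoxyphenoxy]acetate | COC(=O)CCc1cc(OC)c(OCC(=O)OC(C)(C)C)c(OC)c1
F2 | step 6 | 2-[4-(3-methoxy-3-oxopropyl)-2,6-dimethoxyphenoxy]acetic acid | COC(=O)CCc1cc(OC)c(OCC(=O)O)c(OC)c1
F3 | step 6 | (S)-4-benzyl-3-{2-[4-(3-methoxy-3-oxopropyl)-2,6-dimethoxyphenoxy]acetyl}oxazolidin-2-one | COC(=O)CCc1cc(OC)c(OCC(=O)N2[C@@H](Cc3ccccc3)COC2=O)c(OC)c1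
F4 | step 6 | (S)-4-benzyl-3-[(2S,3R)-3-(4-benzyloxy-3-methoxyphenyl)-3-hydroxy-2-[4-(3-methoxy-3-oxopropyl)-2,6-dimethoxyphenoxy]propanoyl]oxazolidin-2-one | COc1cc([C@@H](O)[C@@H](C(=O)N2[C@@H](Cc3ccccc3)COC2=O)Oc2c(OC)cc(CCC(=O)OC)cc2OC)ccc1OCc1ccccc1
F5 | step 6 | (1R,2R)-1-(4-benzyloxy-3-methoxyphenyl)-2-[4-(3-hydroxypropyl)-2,6-dimethoxyphenoxy]propane-1,3-diol | COc1cc([C@@H](O)[C@@H](CO)Oc2c(OC)cc(CCCO)cc2OC)ccc1OCc1ccccc1
F6 | step 6 | (2R,3R)-3-(4-benzyloxy-3-methoxyphenyl)-3-hydroxy-2-{2,6-dimethoxy-4-[3-(pivaloyloxy)propyl]phenoxy}propyl pivalate | COc1cc([C@@H](O)[C@@H](COC(=O)C(C)(C)C)Oc2c(OC)cc(CCCOC(=O)C(C)(C)C)cc2OC)ccc1OCc1ccccc1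
F7 | step 6 | (1S,2R)-1-(4-benzyloxy-3-methoxyphenyl)-2-{2,6-dimethoxy-4-[3-(pivaloyloxy)propyl]phenoxy}-3-(pivaloyloxy)propyl 4-nitrobenzoate | COc1cc([C@H](OC(=O)c2ccc(cc2)[N+](=O)[O-])[C@@H](COC(=O)C(C)(C)C)Oc2c(OC)cc(CCCOC(=O)C(C)(C)C)cc2OC)ccc1OCc1ccccc1
F8 | step 6 | (1S,2R)-1-(4-benzyloxy-3-methoxyphenyl)-2-[4-(3-hydroxypropyl)-2,6-dimethoxyphenoxy]propane-1,3-diol | COc1cc([C@H](O)[C@@H](CO)Oc2c(OC)cc(CCCO)cc2OC)ccc1OCc1ccccc1
F9 | step 7 | methyl 3-(4-{[(1S,2R)-1,3-dihydroxy-1-(4-hydroxy-3-methoxyphenyl)propan-2-yl]oxy}-3,5-dimethoxyphenyl)propanoate | COc1cc([C@H](O)[C@@H](CO)Oc2c(OC)cc(CCC(=O)OC)cc2OC)ccc1O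
F10 | step 3 | (S)-4-benzyl-3-(2-bromoacetyl)oxazolidin-2-one | O=C(CBr)N1[C@@H](Cc2ccccc2)COC1=O
F11 | step 3 | {2-[(S)-4-benzyl-2-oxooxazolidin-3-yl]-2-oxoethyl}triphenylphosphonium bromide | [Br-].O=C(C[P+](c1ccccc1)(c1ccccc1)c1ccccc1)N1[C@@H](Cc2ccccc2)COC1=O
F12 | step 3 | (S)-4-benzyl-3-[2-(triphenylphosphoranylidene)acetyl]oxazolidin-2-one | O=C(C=P(c1ccccc1)(c1ccccc1)c1ccccc1)N1[C@@H](Cc2ccccc2)COC1=O
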